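**Retrosynthetic overview**

- Licoleafol ⇒ its tetra-TBS ether ⇒ the (2S)-flavanone carrying an (E)-enal side chain. The side-chain alcohol comes from aldehyde reduction, the enal from cross-metathesis of an 8-allyl group with methacrolein, and the C4 ketone from a 4-methoxyflavan by DDQ/water.
- Feature on which the strategy rests: in the chromanone core, O1–C8a–C4a–C4 at the A/C ring fusion corresponds to an ortho-quinone methide heterodiene, and C2–C3 with the catechol B ring corresponds to a styrene. One inverse-demand hetero-Diels–Alder reaction can therefore form C3–C4 and O1–C2, close the pyran C ring and set C2, with C4 held at the acetal oxidation level.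
- Key disconnection: (2S)-8-allyl-4-methoxyflavan ⇒ 3-allyl-2-hydroxy-4,6-bis(silyloxy)benzaldehyde + trimethyl orthoformate + 3,4-bis(silyloxy)styrene under a chiral Brønsted acid.
- The salicylaldehyde comes from 2,4,6-trihydroxybenzaldehyde (bis-silylation, O-allylation, Claisen rearrangement); the styrene from 3,4-dihydroxybenzaldehyde (silylation, Wittig methylenation).
- Ring order: rings A and B are bought; ring C (the pyran) is the only ring formed, in step 6.

Key step: step 6

**Remarks**

- Flavonoid numbering is used (O1, C2–C4, C4a, C5–C8, C8a; B ring primed). TBS = tert-butyldimethylsilyl, TBSO = its ether.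
- Carbon building blocks are numbered reactants; the line "Reagents that add atoms" lists only unnumbered reagents.
- The enantiomer of the chiral acid in step 6 is chosen to deliver 2S.
- Compound 12 is drawn as the 2,4-cis (2S,4S) isomer expected from an endo approach. A (2S,4R) epimer would be carried through equally, because C4 becomes the carbonyl carbon in step 8.

**Route**

Step 1
Reactants: 1 2,4,6-trihydroxybenzaldehyde
Product: 2 2-hydroxy-4,6-bis(TBSO)benzaldehyde
Conditions: TBSCl (2.1 equiv), imidazole, DMF, 0 °C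
Reagents that add atoms: tert-butyldimethylsilyl chloride, CC(C)(C)[Si](C)(C)Cl
Why: Phenol silylation; the 4-OH and one ortho OH react, while the remaining ortho OH is hydrogen-bonded to the aldehyde and reacts much more slowly, so two equivalents should stop at the bis-ether.

Step 2
Reactants: 2 2-hydroxy-4,6-bis(TBSO)benzaldehyde; 3 allyl alcohol
Product: 4 2-(allyloxy)-4,6-bis(TBSO)benzaldehyde
Conditions: PPh3, DIAD, THF, 0 °C to rt
Reagents that add atoms: none
Why: Mitsunobu etherification of the acidic chelated phenol with a primary alcohol runs under neutral conditions and spares the base-labile aryl silyl ethers.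

Step 3
Reactants: 4 2-(allyloxy)-4,6-bis(TBSO)benzaldehyde
Product: 5 3-allyl-2-hydroxy-4,6-bis(TBSO)benzaldehyde
Conditions: PhNEt2, 190 °C (sealed tube, argon)
Reagents that add atoms: none
Why: The aromatic Claisen rearrangement ([3,3]-sigmatropic shift) delivers the allyl group to C3, the only unsubstituted ortho position of the allyl ether, and tautomerisation restores the phenol; no silyl ether is ortho to the new OH, so silyl migration is not expected.

Step 4
Reactants: 6 3,4-dihydroxybenzaldehyde
Product: 7 3,4-bis(TBSO)benzaldehyde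
Conditions: TBSCl (2.3 equiv), imidazole, DMF, rt
Reagents that add atoms: tert-butyldimethylsilyl chloride, CC(C)(C)[Si](C)(C)Cl
Why: Standard silylation of both catechol hydroxyls.

Step 5
Reactants: 7 3,4-bis(TBSO)benzaldehyde
Product: 8 3,4-bis(TBSO)styrene
Conditions: Ph3PCH3Br (slight excess over base), KOtBu, THF, 0 °C to rt
Reagents that add atoms: methyltriphenylphosphonium bromide, C[P+](c1ccccc1)(c1ccccc1)c1ccccc1.[Br-]
Why: Wittig methylenation of an aromatic aldehyde with the non-stabilised ylide; keeping the phosphonium salt in slight excess leaves no free alkoxide to attack the aryl silyl ethers.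

Step 6
Reactants: 5 3-allyl-2-hydroxy-4,6-bis(TBSO)benzaldehyde; 8 3,4-bis(TBSO)styrene; 9 trimethyl orthoformate
Product: 12 (2S,4S)-8-allyl-4-methoxy-5,7-bis(TBSO)-2-[3,4-bis(TBSO)phenyl]chroman, via dimethyl acetal 10 (not isolated), via oxocarbenium ion 11 (not isolated)
Conditions: TRIP-type BINOL phosphoric acid (10 mol%; the N-triflylphosphoramide congener if ionisation is slow; in either case one antipode, chosen for 2S), 8 (2 equiv), 9 (1.5 equiv), 5 Å MS, toluene, −30 °C
Reagents that add atoms: none
Why: Proposed new method: the acid converts 5 with the orthoformate into acetal 10 and, by loss of methanol, into oxocarbenium ion 11 (an O-protonated 4-methoxy-o-quinone methide), which the chiral phosphate holds by a hydrogen bond to the phenol and by ion pairing; the CH2 terminus of 8 adds to the carbenium carbon (C3–C4) and the phenol oxygen captures the developing para-silyloxybenzylic cation (O1–C2), an asynchronous inverse-demand hetero-Diels–Alder reaction. The closest known reactions are the achiral Lewis-acid coupling of salicylaldehydes, orthoformates and styrenes to 2,4-cis-4-methoxy-2-arylchromans and chiral phosphoric acid-catalysed [4+2] additions of o-quinone methides to styrenes; the chiral-acid three-component form has not been shown. The pyran ring closes by [4+2] cycloaddition, which in its stepwise limit is a 6-exo-trig capture of the benzylic cation by O1. C2 (S) and C4 are set together by the catalyst-bound ion pair: the phosphate shields one face of 11 and the endo approach, dominant in the achiral reaction, gives the 2,4-cis product. The step needs both face selectivity and endo selectivity, because a trans isomer formed on the same face would be 2R and would erode the ee after C4 oxidation. The regiochemistry follows from the cation-stabilising 4-silyloxy group of 8, and the plain allyl group of 5 is too weak a nucleophile to compete and cannot cyclise under acid as a prenyl-type chain would.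

Step 7
Reactants: 12 (2S,4S)-8-allyl-4-methoxy-5,7-bis(TBSO)-2-[3,4-bis(TBSO)phenyl]chroman; 13 methacrolein
Product: 14 (E)-4-[(2S,4S)-4-methoxy-5,7-bis(TBSO)-2-(3,4-bis(TBSO)phenyl)chroman-8-yl]-2-methylbut-2-enal
Conditions: Hoveyda–Grubbs II (5 mol%), 13 (10 equiv), 1,4-benzoquinone (10 mol%), CH2Cl2, 40 °C
Reagents that add atoms: none
Why: Olefin cross-metathesis of a terminal allylarene with excess methacrolein should give the trisubstituted enal as the E isomer (CHO trans to the chain, thermodynamic control); the electron-poor enal also deactivates the benzylic/allylic CH2 towards the oxidant of step 8.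

Step 8
Reactants: 14 (E)-4-[(2S,4S)-4-methoxy-5,7-bis(TBSO)-2-(3,4-bis(TBSO)phenyl)chroman-8-yl]-2-methylbut-2-enal
Product: 16 (E)-4-[(2S)-4-oxo-5,7-bis(TBSO)-2-(3,4-bis(TBSO)phenyl)chroman-8-yl]-2-methylbut-2-enal, via C4 methyl hemiketal 15 (not isolated)
Conditions: DDQ (1.3 equiv), CH2Cl2/pH 7 phosphate buffer, 0 °C to rt
Reagents that add atoms: water, O
Why: DDQ abstracts the C4 hydride, which is benzylic to the 5,7,8a-trioxygenated A ring and α to the methoxy oxygen (the mechanism of oxidative cleavage of electron-rich benzyl ethers); water adds to the oxocarbenium ion and hemiketal 15 loses methanol to give the ketone, while C2–H (α to a less donating aryloxy oxygen, on a less activated ring) and the enal-deactivated side chain should react more slowly, so both C4 epimers converge and C2 is untouched.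

Step 9
Reactants: 16 (E)-4-[(2S)-4-oxo-5,7-bis(TBSO)-2-(3,4-bis(TBSO)phenyl)chroman-8-yl]-2-methylbut-2-enal
Product: 17 (2S)-5,7-bis(TBSO)-2-[3,4-bis(TBSO)phenyl]-8-[(E)-4-hydroxy-3-methylbut-2-enyl]chroman-4-one
Conditions: NaBH4 (1 equiv), THF/EtOH, −40 °C, then aq NH4Cl
Reagents that add atoms: none
Why: Chemoselective 1,2-reduction of the aldehyde by borohydride at low temperature; the C4 ketone, an electron-rich aryl ketone flanked by the 5-silyloxy group, is far less electrophilic, and the cold, short, weakly basic conditions should not open the pyranone ring.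

Step 10
Reactants: 17 (2S)-5,7-bis(TBSO)-2-[3,4-bis(TBSO)phenyl]-8-[(E)-4-hydroxy-3-methylbut-2-enyl]chroman-4-one
Product: 18 licoleafol, (2S)-2-(3,4-dihydroxyphenyl)-5,7-dihydroxy-8-[(E)-4-hydroxy-3-methylbut-2-enyl]chroman-4-one
Conditions: HF·pyridine, pyridine, THF, 0 °C to rt
Reagents that add atoms: none
Why: Fluoride cleavage of the four aryl silyl ethers under buffered, weakly acidic conditions avoids the phenoxides that would open the flavanone to the chalcone and erode C2, and the buffering should spare the allylic alcohol and the catechol.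

**Compound list**

1 | 2,4,6-trihydroxybenzaldehyde | O=Cc1c(O)cc(O)cc1O | starting material
2 | 2-hydroxy-4,6-bis(TBSO)benzaldehyde | O=Cc1c(O)cc(O[Si](C)(C)C(C)(C)C)cc1O[Si](C)(C)C(C)(C)C | intermediate
3 | allyl alcohol | C=CCO | starting material
4 | 2-(allyloxy)-4,6-bis(TBSO)benzaldehyde | C=CCOc1cc(O[Si](C)(C)C(C)(C)C)cc(O[Si](C)(C)C(C)(C)C)c1C=O | intermediate
5 | 3-allyl-2-hydroxy-4,6-bis(TBSO)benzaldehyde | C=CCc1c(O[Si](C)(C)C(C)(C)C)cc(O[Si](C)(C)C(C)(C)C)c(C=O)c1O | intermediate
6 | 3,4-dihydroxybenzaldehyde | O=Cc1ccc(O)c(O)c1 | starting material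
7 | 3,4-bis(TBSO)benzaldehyde | O=Cc1ccc(O[Si](C)(C)C(C)(C)C)c(O[Si](C)(C)C(C)(C)C)c1 | intermediate
8 | 3,4-bis(TBSO)styrene | C=Cc1ccc(O[Si](C)(C)C(C)(C)C)c(O[Si](C)(C)C(C)(C)C)c1 | intermediate
9 | trimethyl orthoformate | COC(OC)OC | starting material
10 | 6-allyl-2-(dimethoxymethyl)-3,5-bis(TBSO)phenol (dimethyl acetal of 5) | C=CCc1c(O[Si](C)(C)C(C)(C)C)cc(O[Si](C)(C)C(C)(C)C)c(C(OC)OC)c1O | intermediate
11 | oxocarbenium ion from 10 (O-protonated 4-methoxy-o-quinone methide, paired with the chiral phosphate) | C=CCc1c(O[Si](C)(C)C(C)(C)C)cc(O[Si](C)(C)C(C)(C)C)c(C=[O+]C)c1O | intermediate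
12 | (2S,4S)-8-allyl-4-methoxy-5,7-bis(TBSO)-2-[3,4-bis(TBSO)phenyl]chroman (2,4-cis) | C=CCc1c(O[Si](C)(C)C(C)(C)C)cc(O[Si](C)(C)C(C)(C)C)c2c1O[C@H](c1ccc(O[Si](C)(C)C(C)(C)C)c(O[Si](C)(C)C(C)(C)C)c1)C[C@@H]2OC | intermediate
13 | methacrolein | C=C(C)C=O | starting material
14 | (E)-4-[(2S,4S)-4-methoxy-5,7-bis(TBSO)-2-(3,4-bis(TBSO)phenyl)chroman-8-yl]-2-methylbut-2-enal | C/C(=C\Cc1c(O[Si](C)(C)C(C)(C)C)cc(O[Si](C)(C)C(C)(C)C)c2c1O[C@H](c1ccc(O[Si](C)(C)C(C)(C)C)c(O[Si](C)(C)C(C)(C)C)c1)C[C@@H]2OC)C=O | intermediate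
15 | C4 methyl hemiketal of 16 (4-hydroxy-4-methoxy; C4 configuration undefined, transient) | C/C(=C\Cc1c(O[Si](C)(C)C(C)(C)C)cc(O[Si](C)(C)C(C)(C)C)c2c1O[C@H](c1ccc(O[Si](C)(C)C(C)(C)C)c(O[Si](C)(C)C(C)(C)C)c1)CC2(O)OC)C=O | intermediate
16 | (E)-4-[(2S)-4-oxo-5,7-bis(TBSO)-2-(3,4-bis(TBSO)phenyl)chroman-8-yl]-2-methylbut-2-enal | C/C(=C\Cc1c(O[Si](C)(C)C(C)(C)C)cc(O[Si](C)(C)C(C)(C)C)c2c1O[C@H](c1ccc(O[Si](C)(C)C(C)(C)C)c(O[Si](C)(C)C(C)(C)C)c1)CC2=O)C=O | intermediate
17 | (2S)-5,7-bis(TBSO)-2-[3,4-bis(TBSO)phenyl]-8-[(E)-4-hydroxy-3-methylbut-2-enyl]chroman-4-one (tetra-O-TBS-licoleafol) | C/C(=C\Cc1c(O[Si](C)(C)C(C)(C)C)cc(O[Si](C)(C)C(C)(C)C)c2c1O[C@H](c1ccc(O[Si](C)(C)C(C)(C)C)c(O[Si](C)(C)C(C)(C)C)c1)CC2=O)CO | intermediate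
18 | licoleafol | C/C(=C\Cc1c(O)cc(O)c2c1O[C@H](c1ccc(O)c(O)c1)CC2=O)CO | target

**Step count**

Total: 10 steps. Longest linear sequence: 8 steps (steps 1, 2, 3, 6, 7, 8, 9, 10, from 2,4,6-trihydroxybenzaldehyde).

**Steps most likely to fail**

Step 6 (proposed new method). The ion pair may be too loose to discriminate the two faces of the oxocarbenium ion or the endo and exo approaches, which would lower the enantiomeric purity at C2 once C4 is oxidised. Acid-induced oligomerisation of the electron-rich styrene may outrun the cycloaddition, and re-ionisation at C4 may lead to loss of methanol and a flav-3-ene. The fallback uses known chemistry and gives up asymmetric induction. It sets out from 5, 8 and 9, which are coupled with an achiral Lewis acid (Sc(OTf)3, CH2Cl2, 0 °C), the established form of this three-component reaction, to give the racemic 2,4-cis 4-methoxyflavan F1. Cross-metathesis with 13 under the conditions of step 7 should give the racemic enal F2, and DDQ/water under the conditions of step 8 the racemic flavanone enal F3. F3 has a single stereocentre and is resolved by preparative chromatography on a polysaccharide chiral stationary phase. The (2S)-enantiomer is 16, where the fallback rejoins the route; the (2R)-enantiomer F4 is set aside.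

Step 8. Hydride abstraction may compete at C2–H or at the side-chain CH2, and the acidic hydroquinone may promote loss of methanol to a flav-3-ene that is then over-oxidised. The fallback sets out from 14 and avoids a hydride-abstracting oxidant. The methoxy group is exchanged for hydroxyl by mild acid solvolysis through the C4 cation (PPTS, THF/H2O, 0 °C to rt) to give the flavan-4-ol F5. This is oxidised with Dess–Martin periodinane (NaHCO3, CH2Cl2) to 16, where the route continues.

Step 7. Ruthenium hydride species may isomerise the allyl group into conjugation with the arene, the allylarene may homodimerise, or coupling with the 1,1-disubstituted enal may stall. The fallback sets out from 12 and builds the enal by carbonyl olefination instead of metathesis. Lemieux–Johnson cleavage (OsO4 cat., NaIO4, 2,6-lutidine, dioxane/H2O) gives the arylacetaldehyde F6. Wittig reaction with the stabilised ylide 2-(triphenylphosphoranylidene)propanal (toluene, 80 °C) should then give the (E)-enal 14, where the route continues.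

**Further compounds**

F1 | step 6 | racemic 2,4-cis 8-allyl-4-methoxy-5,7-bis(TBSO)-2-[3,4-bis(TBSO)phenyl]chroman | C=CCc1c(O[Si](C)(C)C(C)(C)C)cc(O[Si](C)(C)C(C)(C)C)c2c1OC(c1ccc(O[Si](C)(C)C(C)(C)C)c(O[Si](C)(C)C(C)(C)C)c1)CC2OC
F2 | step 6 | racemic (E)-4-[4-methoxy-5,7-bis(TBSO)-2-(3,4-bis(TBSO)phenyl)chroman-8-yl]-2-methylbut-2-enal | C/C(=C\Cc1c(O[Si](C)(C)C(C)(C)C)cc(O[Si](C)(C)C(C)(C)C)c2c1OC(c1ccc(O[Si](C)(C)C(C)(C)C)c(O[Si](C)(C)C(C)(C)C)c1)CC2OC)C=O
F3 | step 6 | racemic (E)-4-[4-oxo-5,7-bis(TBSO)-2-(3,4-bis(TBSO)phenyl)chroman-8-yl]-2-methylbut-2-enal | C/C(=C\Cc1c(O[Si](C)(C)C(C)(C)C)cc(O[Si](C)(C)C(C)(C)C)c2c1OC(c1ccc(O[Si](C)(C)C(C)(C)C)c(O[Si](C)(C)C(C)(C)C)c1)CC2=O)C=O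
F4 | step 6 | (2R)-enantiomer of 16 | C/C(=C\Cc1c(O[Si](C)(C)C(C)(C)C)cc(O[Si](C)(C)C(C)(C)C)c2c1O[C@@H](c1ccc(O[Si](C)(C)C(C)(C)C)c(O[Si](C)(C)C(C)(C)C)c1)CC2=O)C=O
F5 | step 8 | (E)-4-[(2S)-4-hydroxy-5,7-bis(TBSO)-2-(3,4-bis(TBSO)phenyl)chroman-8-yl]-2-methylbut-2-enal (flavan-4-ol, either C4 epimer) | C/C(=C\Cc1c(O[Si](C)(C)C(C)(C)C)cc(O[Si](C)(C)C(C)(C)C)c2c1O[C@H](c1ccc(O[Si](C)(C)C(C)(C)C)c(O[Si](C)(C)C(C)(C)C)c1)CC2O)C=O
F6 | step 7 | 2-[(2S,4S)-4-methoxy-5,7-bis(TBSO)-2-(3,4-bis(TBSO)phenyl)chroman-8-yl]acetaldehyde | O=CCc1c(O[Si](C)(C)C(C)(C)C)cc(O[Si](C)(C)C(C)(C)C)c2c1O[C@H](c1ccc(O[Si](C)(C)C(C)(C)C)c(O[Si](C)(C)C(C)(C)C)c1)C[C@@H]2OC
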